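The apigenin half (flavone 2) is not made by biaryl coupling. Its C8, which carries the chromene ring and is bonded to C8a beside O1, is traced back to a benzylic CH2 on C2 of a 4-pyranone (ring C) whose C3 bears a methyl ester. One operation acetylates that benzylic carbon (C7–C8) and closes ring A (C4a, C5, C6, C7, C8, C8a) by Dieckmann attack on the ester (C5–C6), so only the 8-aryl isomer can form. The precursor is a 2-(chromenylmethyl)-6-aryl-4-oxopyran-3-carboxylate assembled from a chromenylacetic acid and an arylpropiolic acid. A bromide at chromene C6 later becomes flavone 1 by borylation and oxidative Heck coupling.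

Key step: step 10

Assumption: the target has no stereocentre, and the biaryl axis between chromene C8 and flavone C8 is taken as not configurationally fixed, so no stereocontrol is planned.

**Route**

Step 1
Reactants: 1 methyl 2-(2-hydroxyphenyl)acetate
Product: 2 methyl 2-(5-bromo-2-hydroxyphenyl)acetate
Conditions: NBS (1.0 equiv), MeCN, 0 °C → rt
Reagents that add atoms: N-bromosuccinimide, O=C1CCC(=O)N1Br
Why: Electrophilic aromatic bromination, in which the free hydroxyl directs to its open para position and the remaining ortho site is the more hindered one.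

Step 2
Reactants: 2 methyl 2-(5-bromo-2-hydroxyphenyl)acetate; 3 3-chloro-3-methylbut-1-yne
Product: 4 methyl 2-[5-bromo-2-(2-methylbut-3-yn-2-yloxy)phenyl]acetate
Conditions: CuCl2·2H2O (1 mol%), DBU (1.5 equiv), MeCN, 0 °C
Reagents that add atoms: none
Why: Copper-catalysed propargylic O-alkylation of a phenol with a tertiary propargylic chloride, the standard entry to aryl 1,1-dimethylpropargyl ethers, run cold so that the phenoxide is alkylated before it can attack its own ester.

Step 3
Reactants: 4 methyl 2-[5-bromo-2-(2-methylbut-3-yn-2-yloxy)phenyl]acetate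
Product: 6 methyl 2-(6-bromo-2,2-dimethylchromen-8-yl)acetate, via allenylphenol 5 (not isolated)
Conditions: N,N-diethylaniline, 190 °C
Reagents that add atoms: none
Why: Aromatic propargyl Claisen rearrangement to the only free ortho carbon, after which the allenylphenol should close by 1,5-hydrogen shift and oxa-6π electrocyclisation to the 2,2-dimethylchromene.

Step 4
Reactants: 6 methyl 2-(6-bromo-2,2-dimethylchromen-8-yl)acetate
Product: 7 2-(6-bromo-2,2-dimethylchromen-8-yl)acetic acid
Conditions: LiOH·H2O (3 equiv), THF/MeOH/H2O, rt; 1 M HCl to pH 3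
Reagents that add atoms: lithium hydroxide, [Li+].[OH-]
Why: Plain ester saponification, which the aryl bromide and the chromene alkene should tolerate.

Step 5
Reactants: 7 2-(6-bromo-2,2-dimethylchromen-8-yl)acetic acid; 8 potassium 3-methoxy-3-oxopropanoate
Product: 11 methyl 4-(6-bromo-2,2-dimethylchromen-8-yl)-3-oxobutanoate, via acyl imidazole 9 (not isolated), via acylmalonic half ester 10 (not isolated)
Conditions: 1,1'-carbonyldiimidazole (1.2 equiv), THF, rt; then 8 (2 equiv), MgCl2 (1.5 equiv), THF, rt → 50 °C; 1 M HCl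
Reagents that add atoms: none
Why: Masamune–Brooks homologation, in which the magnesium enolate of the malonate half ester is C-acylated by the acyl imidazole and the adduct decarboxylates to the β-keto ester.

Step 6
Reactants: 12 4-iodophenol
Product: 13 1-iodo-4-(methoxymethoxy)benzene
Conditions: MOMCl (1.3 equiv), i-Pr2NEt (1.5 equiv), CH2Cl2, 0 °C → rt
Reagents that add atoms: chloromethyl methyl ether, COCCl
Why: O-alkylation of the phenol to its methoxymethyl ether, a group that is stable to the later bases and falls with all the other phenol protecting groups in the last step.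

Step 7
Reactants: 13 1-iodo-4-(methoxymethoxy)benzene; 14 propiolic acid
Product: 15 3-[4-(methoxymethoxy)phenyl]prop-2-ynoic acid
Conditions: Pd(PPh3)4 (2.5 mol%), DBU (2.5 equiv), DMSO, 35 °C; cold 10% citric acid
Reagents that add atoms: none
Why: Copper-free Sonogashira coupling of an aryl iodide with propiolic acid (as its amidinium carboxylate) on zerovalent palladium, kept near room temperature so that the product should not decarboxylate.

Step 8
Reactants: 15 3-[4-(methoxymethoxy)phenyl]prop-2-ynoic acid; 11 methyl 4-(6-bromo-2,2-dimethylchromen-8-yl)-3-oxobutanoate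
Product: 17 methyl 2-[2-(6-bromo-2,2-dimethylchromen-8-yl)acetyl]-5-[4-(methoxymethoxy)phenyl]-3-oxopent-4-ynoate, via ynoyl chloride 16 (not isolated)
Conditions: 15, 1-chloro-N,N,2-trimethylprop-1-en-1-amine (1.1 equiv), CH2Cl2, 0 °C → rt; then added to 11, MgCl2 (1.2 equiv), pyridine (2.5 equiv), CH2Cl2, 0 °C
Reagents that add atoms: none
Why: The chloroenamine makes the acid chloride without releasing HCl (sparing the acetal and the triple bond), and magnesium chloride/pyridine soft enolisation then gives chelation-controlled C-acylation of the β-keto ester at its central carbon.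

Step 9
Reactants: 17 methyl 2-[2-(6-bromo-2,2-dimethylchromen-8-yl)acetyl]-5-[4-(methoxymethoxy)phenyl]-3-oxopent-4-ynoate
Product: 18 methyl 2-[(6-bromo-2,2-dimethylchromen-8-yl)methyl]-6-[4-(methoxymethoxy)phenyl]-4-oxopyran-3-carboxylate
Conditions: Ph3PAuCl (5 mol%), AgOTf (5 mol%), CH2Cl2, rt
Reagents that add atoms: none
Why: Monovalent-gold-catalysed 6-endo-dig cycloisomerisation, in which the enolised ketone oxygen adds to the aryl-bearing carbon of the π-activated ynone, as known for alkynyl 1,3-dicarbonyl compounds going to 4-pyranones; the ketone oxygen should outcompete the ester oxygen and the five-membered mode.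

Step 10
Reactants: 18 methyl 2-[(6-bromo-2,2-dimethylchromen-8-yl)methyl]-6-[4-(methoxymethoxy)phenyl]-4-oxopyran-3-carboxylate; 19 1-acetylimidazole
Product: 21 8-(6-bromo-2,2-dimethylchromen-8-yl)-5,7-dihydroxy-2-[4-(methoxymethoxy)phenyl]chromen-4-one, via methyl ketone 20 (not isolated)
Conditions: LiN(SiMe3)2 (2.2 equiv), THF, −78 °C; 19 (1.2 equiv), −78 → −20 °C; LiN(SiMe3)2 (2.5 equiv), −20 °C → rt; cold 1 M HCl to pH 4
Reagents that add atoms: none
Why: Proposed new method: LiN(SiMe3)2 removes a proton from the CH2 of 18, which is acidified through C2=C3 by both the ring carbonyl and the ester, and the extended enolate is acetylated by 19 at the exocyclic carbon to give 20 (held as its enolate by the second equivalent of base); further base then generates a small share of the methyl ketone enolate, whose carbon adds to the neighbouring ester, methoxide leaves and the triketone tautomerises to the 5,7-dihydroxy arene. The closest known reactions are toluate-anion annulations of the Staunton–Weinreb type, the base cyclisation of 2-(2-oxopropyl)benzoates to naphthalene-1,3-diols, and the side-chain deprotonation and acylation of 2-alkyl-4-pyranones. Ring A closes in a 6-(enolendo)-exo-trig Dieckmann mode. No stereocentre is formed. The step needs acylation at the exocyclic carbon and not at oxygen or at C3: attack at C3 would create a quaternary centre and break the pyranone conjugation, and any O-acetyl enol ester is itself an acyl donor that can pass the group on to carbon. The choice between an 8-aryl and a 6-aryl flavone does not arise, because the aryl-bearing carbon is already bonded to the carbon next to the ring oxygen.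

Step 11
Reactants: 21 8-(6-bromo-2,2-dimethylchromen-8-yl)-5,7-dihydroxy-2-[4-(methoxymethoxy)phenyl]chromen-4-one
Product: 22 8-(6-bromo-2,2-dimethylchromen-8-yl)-5,7-bis(methoxymethoxy)-2-[4-(methoxymethoxy)phenyl]chromen-4-one
Conditions: NaH (3 equiv), MOMCl (3 equiv), DMF, 0 °C → rt
Reagents that add atoms: chloromethyl methyl ether, COCCl
Why: O-alkylation of both phenoxides, with NaH in DMF used because the hydrogen-bonded 5-hydroxyl does not react under amine-base conditions.

Step 12
Reactants: 22 8-(6-bromo-2,2-dimethylchromen-8-yl)-5,7-bis(methoxymethoxy)-2-[4-(methoxymethoxy)phenyl]chromen-4-one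
Product: 23 8-[2,2-dimethyl-6-(4,4,5,5-tetramethyl-1,3,2-dioxaborolan-2-yl)chromen-8-yl]-5,7-bis(methoxymethoxy)-2-[4-(methoxymethoxy)phenyl]chromen-4-one
Conditions: B2pin2 (1.5 equiv), Pd(dppf)Cl2 (5 mol%), KOAc (3 equiv), 1,4-dioxane, 90 °C
Reagents that add atoms: bis(pinacolato)diboron, CC1(C)OB(OC1(C)C)B1OC(C)(C)C(C)(C)O1
Why: Miyaura borylation of an unhindered, electron-rich aryl bromide, to which the flavone, the acetals and the chromene alkene should be inert.

Step 13
Reactants: 24 5,7-dihydroxychromen-4-one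
Product: 25 5,7-bis(methoxymethoxy)chromen-4-one
Conditions: NaH (2.5 equiv), MOMCl (2.5 equiv), DMF, 0 °C → rt
Reagents that add atoms: chloromethyl methyl ether, COCCl
Why: The same phenol O-alkylation as in step 11, giving a chromone partner with no free hydroxyl for the palladium step.

Step 14
Reactants: 23 8-[2,2-dimethyl-6-(4,4,5,5-tetramethyl-1,3,2-dioxaborolan-2-yl)chromen-8-yl]-5,7-bis(methoxymethoxy)-2-[4-(methoxymethoxy)phenyl]chromen-4-one; 25 5,7-bis(methoxymethoxy)chromen-4-one
Product: 26 8-{6-[5,7-bis(methoxymethoxy)-4-oxochromen-2-yl]-2,2-dimethylchromen-8-yl}-5,7-bis(methoxymethoxy)-2-[4-(methoxymethoxy)phenyl]chromen-4-one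
Conditions: Pd(O2CCF3)2 (10 mol%), O2 (1 atm), DMSO, 80 °C, 25 (2 equiv)
Reagents that add atoms: none
Why: Oxidative boron-Heck arylation of a chromone at C2 (transmetalation to divalent palladium, carbopalladation of the enone, β-hydride elimination through the palladium enolate, reoxidation by O2), a known route from chromones to flavones under conditions that should also dehydrogenate any flavanone formed by conjugate addition.

Step 15
Reactants: 26 8-{6-[5,7-bis(methoxymethoxy)-4-oxochromen-2-yl]-2,2-dimethylchromen-8-yl}-5,7-bis(methoxymethoxy)-2-[4-(methoxymethoxy)phenyl]chromen-4-one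
Product: 27 8-[6-(5,7-dihydroxy-4-oxochromen-2-yl)-2,2-dimethylchromen-8-yl]-5,7-dihydroxy-2-(4-hydroxyphenyl)chromen-4-one
Conditions: 3 M HCl (aq.), MeOH/THF, 50 °C
Reagents that add atoms: none
Why: Acid-catalysed acetal exchange should remove all five methoxymethyl groups at once under conditions routinely survived by 2,2-dimethylchromenes that carry an electron-poor aryl ring.

**Compound list**

1 | methyl 2-(2-hydroxyphenyl)acetate | COC(=O)Cc1ccccc1O | starting material
2 | methyl 2-(5-bromo-2-hydroxyphenyl)acetate | COC(=O)Cc1cc(Br)ccc1O | intermediate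
3 | 3-chloro-3-methylbut-1-yne | CC(C)(Cl)C#C | starting material
4 | methyl 2-[5-bromo-2-(2-methylbut-3-yn-2-yloxy)phenyl]acetate | COC(=O)Cc1cc(Br)ccc1OC(C)(C)C#C | intermediate
5 | methyl 2-[5-bromo-2-hydroxy-3-(3-methylbuta-1,2-dien-1-yl)phenyl]acetate | COC(=O)Cc1cc(Br)cc(C=C=C(C)C)c1O | intermediate (not isolated)
6 | methyl 2-(6-bromo-2,2-dimethylchromen-8-yl)acetate | COC(=O)Cc1cc(Br)cc2C=CC(C)(C)Oc12 | intermediate
7 | 2-(6-bromo-2,2-dimethylchromen-8-yl)acetic acid | OC(=O)Cc1cc(Br)cc2C=CC(C)(C)Oc12 | intermediate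
8 | potassium 3-methoxy-3-oxopropanoate | COC(=O)CC(=O)[O-].[K+] | starting material
9 | 2-(6-bromo-2,2-dimethylchromen-8-yl)-1-(imidazol-1-yl)ethan-1-one | O=C(Cc1cc(Br)cc2C=CC(C)(C)Oc12)n1ccnc1 | intermediate (not isolated)
10 | 2-[2-(6-bromo-2,2-dimethylchromen-8-yl)acetyl]-3-methoxy-3-oxopropanoic acid (magnesium carboxylate in the flask; labile CH, racemic) | COC(=O)C(C(=O)O)C(=O)Cc1cc(Br)cc2C=CC(C)(C)Oc12 | intermediate (not isolated)
11 | methyl 4-(6-bromo-2,2-dimethylchromen-8-yl)-3-oxobutanoate | COC(=O)CC(=O)Cc1cc(Br)cc2C=CC(C)(C)Oc12 | intermediate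
12 | 4-iodophenol | Oc1ccc(I)cc1 | starting material
13 | 1-iodo-4-(methoxymethoxy)benzene | COCOc1ccc(I)cc1 | intermediate
14 | propiolic acid | C#CC(=O)O | starting material
15 | 3-[4-(methoxymethoxy)phenyl]prop-2-ynoic acid | COCOc1ccc(cc1)C#CC(=O)O | intermediate
16 | 3-[4-(methoxymethoxy)phenyl]prop-2-ynoyl chloride | COCOc1ccc(cc1)C#CC(Cl)=O | intermediate (not isolated)
17 | methyl 2-[2-(6-bromo-2,2-dimethylchromen-8-yl)acetyl]-5-[4-(methoxymethoxy)phenyl]-3-oxopent-4-ynoate (enolised tricarbonyl) | COC(=O)C(C(=O)Cc1cc(Br)cc2C=CC(C)(C)Oc12)C(=O)C#Cc1ccc(OCOC)cc1 | intermediate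
18 | methyl 2-[(6-bromo-2,2-dimethylchromen-8-yl)methyl]-6-[4-(methoxymethoxy)phenyl]-4-oxopyran-3-carboxylate | COC(=O)C1=C(Cc2cc(Br)cc3C=CC(C)(C)Oc23)OC(c2ccc(OCOC)cc2)=CC1=O | intermediate
19 | 1-acetylimidazole | CC(=O)n1ccnc1 | starting material
20 | methyl 2-[1-(6-bromo-2,2-dimethylchromen-8-yl)-2-oxopropyl]-6-[4-(methoxymethoxy)phenyl]-4-oxopyran-3-carboxylate (present as its enolate; labile CH, racemic) | COC(=O)C1=C(C(C(C)=O)c2cc(Br)cc3C=CC(C)(C)Oc23)OC(c2ccc(OCOC)cc2)=CC1=O | intermediate (not isolated)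
21 | 8-(6-bromo-2,2-dimethylchromen-8-yl)-5,7-dihydroxy-2-[4-(methoxymethoxy)phenyl]chromen-4-one | CC1(C)C=Cc2cc(Br)cc(-c3c(O)cc(O)c4c(=O)cc(-c5ccc(OCOC)cc5)oc34)c2O1 | intermediate
22 | 8-(6-bromo-2,2-dimethylchromen-8-yl)-5,7-bis(methoxymethoxy)-2-[4-(methoxymethoxy)phenyl]chromen-4-one | CC1(C)C=Cc2cc(Br)cc(-c3c(OCOC)cc(OCOC)c4c(=O)cc(-c5ccc(OCOC)cc5)oc34)c2O1 | intermediate
23 | 8-[2,2-dimethyl-6-(4,4,5,5-tetramethyl-1,3,2-dioxaborolan-2-yl)chromen-8-yl]-5,7-bis(methoxymethoxy)-2-[4-(methoxymethoxy)phenyl]chromen-4-one | CC1(C)C=Cc2cc(B3OC(C)(C)C(C)(C)O3)cc(-c3c(OCOC)cc(OCOC)c4c(=O)cc(-c5ccc(OCOC)cc5)oc34)c2O1 | intermediate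
24 | 5,7-dihydroxychromen-4-one | O=c1ccoc2cc(O)cc(O)c12 | starting material
25 | 5,7-bis(methoxymethoxy)chromen-4-one | COCOc1cc(OCOC)c2c(=O)ccoc2c1 | intermediate
26 | 8-{6-[5,7-bis(methoxymethoxy)-4-oxochromen-2-yl]-2,2-dimethylchromen-8-yl}-5,7-bis(methoxymethoxy)-2-[4-(methoxymethoxy)phenyl]chromen-4-one | CC1(C)C=Cc2cc(-c3cc(=O)c4c(OCOC)cc(OCOC)cc4o3)cc(-c3c(OCOC)cc(OCOC)c4c(=O)cc(-c5ccc(OCOC)cc5)oc34)c2O1 | intermediate
27 | 8-[6-(5,7-dihydroxy-4-oxochromen-2-yl)-2,2-dimethylchromen-8-yl]-5,7-dihydroxy-2-(4-hydroxyphenyl)chromen-4-one (CNP0135272.0) | CC1(C)C=Cc2cc(-c3cc(=O)c4c(O)cc(O)cc4o3)cc(-c3c(O)cc(O)c4c(=O)cc(-c5ccc(O)cc5)oc34)c2O1 | target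

**Step count and risks**

Total step count: 15. Longest linear sequence: 12 (steps 1–5, 8–12, 14, 15).

Steps most likely to fail:

1. Step 10. The annulation may fail in several ways:
   - the acetyl group may be transferred to oxygen and stay there;
   - 19 may be deprotonated by the excess amide base and quench the carbanion;
   - the reaction may stall at the stabilised enolate of 20, because the methyl ketone enolate is too sparsely populated;
   - that enolate may close through oxygen onto the ester to an enol lactone;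
   - the base may open the pyranone ring.

   Fallback (known chemistry, accepting a hindered coupling): ring A is bought in and the biaryl bond is made by Suzuki coupling. The fallback sets out from 3 and from two purchased compounds, 4-bromo-2-iodophenol (Oc1ccc(Br)cc1I) and apigenin (O=c1cc(-c2ccc(O)cc2)oc2cc(O)cc(O)c12), and comes back to the route at 22. 4-Bromo-2-iodophenol is etherified with 3 (CuCl2·2H2O, DBU, MeCN, 0 °C) to 4-bromo-2-iodo-1-(2-methylbut-3-yn-2-yloxy)benzene F1. Heating F1 in N,N-diethylaniline should give 6-bromo-8-iodo-2,2-dimethylchromene F2 by the same Claisen cascade as in step 3. Selective Miyaura borylation at the carbon–iodine bond (B2pin2, Pd(dppf)Cl2, KOAc, DMSO, 60 °C) should then give 2-(6-bromo-2,2-dimethylchromen-8-yl)-4,4,5,5-tetramethyl-1,3,2-dioxaborolane F3. Apigenin is converted with NaH and MOMCl in DMF into 5,7-bis(methoxymethoxy)-2-[4-(methoxymethoxy)phenyl]chromen-4-one F4. Iodination of F4 with N-iodosuccinimide in DMF, which goes to C8 when O5 is alkylated, should give 8-iodo-5,7-bis(methoxymethoxy)-2-[4-(methoxymethoxy)phenyl]chromen-4-one F5. Suzuki–Miyaura coupling of F3 with F5 (Pd(OAc)2, SPhos, K3PO4, toluene/H2O, 80 °C, the iodide reacting before the bromide) should give 22. The 8- versus 6-iodination would have to be proven on F5.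

2. Step 14. The aryl–palladium species may insert into the chromene C3=C4 bond instead of the chromone, the boronate may be lost by protodeboronation or homocoupling, or the sequence may stop at the conjugate-addition stage.

   Fallback: bond formation and dehydrogenation are separated. It sets out from 23 and 25 and comes back at 26. Rhodium-catalysed 1,4-addition ([Rh(OH)(cod)]2, aq. KOH, 1,4-dioxane, 60 °C; monovalent rhodium does not engage the unactivated chromene alkene) should give racemic 2-{8-[5,7-bis(methoxymethoxy)-2-[4-(methoxymethoxy)phenyl]-4-oxochromen-8-yl]-2,2-dimethylchromen-6-yl}-5,7-bis(methoxymethoxy)-2,3-dihydrochromen-4-one F6. Dehydrogenation of F6 with DDQ in 1,4-dioxane at 100 °C should give 26.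

3. Step 8. Chloride, pyridine or the enolate may add in conjugate fashion to the ynoyl chloride 16, or acylation may go to oxygen.

   Fallback: the roles of the two halves are exchanged, so that no ynoyl chloride is needed. It sets out from 15 and 7 and comes back at 17. Acid 15 is coupled with 2,2-dimethyl-1,3-dioxane-4,6-dione (DCC, DMAP, CH2Cl2, 0 °C) to 5-{1-hydroxy-3-[4-(methoxymethoxy)phenyl]prop-2-yn-1-ylidene}-2,2-dimethyl-1,3-dioxane-4,6-dione F7. Heating F7 in methanol should give methyl 5-[4-(methoxymethoxy)phenyl]-3-oxopent-4-ynoate F8. Acid 7 is converted with 1-chloro-N,N,2-trimethylprop-1-en-1-amine into 2-(6-bromo-2,2-dimethylchromen-8-yl)acetyl chloride F9. F9 is added to F8 with MgCl2 and pyridine in CH2Cl2 at 0 °C, where C-acylation at the central carbon should give 17.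

**Further compounds**

F1 | step 10 | 4-bromo-2-iodo-1-(2-methylbut-3-yn-2-yloxy)benzene | CC(C)(C#C)Oc1ccc(Br)cc1I
F2 | step 10 | 6-bromo-8-iodo-2,2-dimethylchromene | CC1(C)C=Cc2cc(Br)cc(I)c2O1
F3 | step 10 | 2-(6-bromo-2,2-dimethylchromen-8-yl)-4,4,5,5-tetramethyl-1,3,2-dioxaborolane | CC1(C)C=Cc2cc(Br)cc(B3OC(C)(C)C(C)(C)O3)c2O1
F4 | step 10 | 5,7-bis(methoxymethoxy)-2-[4-(methoxymethoxy)phenyl]chromen-4-one | COCOc1ccc(cc1)-c1cc(=O)c2c(OCOC)cc(OCOC)cc2o1
F5 | step 10 | 8-iodo-5,7-bis(methoxymethoxy)-2-[4-(methoxymethoxy)phenyl]chromen-4-one | COCOc1ccc(cc1)-c1cc(=O)c2c(OCOC)cc(OCOC)c(I)c2o1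
F6 | step 14 | 2-{8-[5,7-bis(methoxymethoxy)-2-[4-(methoxymethoxy)phenyl]-4-oxochromen-8-yl]-2,2-dimethylchromen-6-yl}-5,7-bis(methoxymethoxy)-2,3-dihydrochromen-4-one (racemic) | CC1(C)C=Cc2cc(C3CC(=O)c4c(OCOC)cc(OCOC)cc4O3)cc(-c3c(OCOC)cc(OCOC)c4c(=O)cc(-c5ccc(OCOC)cc5)oc34)c2O1
F7 | step 8 | 5-{1-hydroxy-3-[4-(methoxymethoxy)phenyl]prop-2-yn-1-ylidene}-2,2-dimethyl-1,3-dioxane-4,6-dione | COCOc1ccc(cc1)C#CC(O)=C1C(=O)OC(C)(C)OC1=O
F8 | step 8 | methyl 5-[4-(methoxymethoxy)phenyl]-3-oxopent-4-ynoate | COC(=O)CC(=O)C#Cc1ccc(OCOC)cc1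
F9 | step 8 | 2-(6-bromo-2,2-dimethylchromen-8-yl)acetyl chloride | O=C(Cl)Cc1cc(Br)cc2C=CC(C)(C)Oc12
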